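Time was what I counted for the east flask, in half-lives of D.

| setting | green | violet | ochre | south-west | north | east | north-east |
|---|---|---|---|---|---|---|---|
| D | 0.050 M | 0.070 M | 0.11 M | 0.050 M (fed, over 4.80 min) | 0.050 M | 0.050 M | 0.050 M |
| E | 0.10 M | 0.10 M | 0.10 M | 0.100 M | 0.100 M | 0.100 M (fed, over 4.80 min) | 0.100 M |
| remark | run made earlier | run made earlier | run made earlier | a stirred flask in which D is dosed at a steady rate over 4.80 min without added volume, worked up at 6.0 min | one stirred flow tank at steady state, fed with the mixture as stated, mean residence time 6.0 min | a stirred flask in which E is dosed at a steady rate over 4.80 min without added volume, worked up at 6.0 min | everything together in a closed stirred flask, run for 6.0 min |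
| time |  |  |  | 6.0 min |  | 6.0 min | 6.0 min |

- green (time / min: Q / %, D / %): 0.250: 0.4, 92.8; 0.667: 4.3, 84.4; 1.33: 10.6, 71.4; 2.00: 16.2, 61.8; 3.00: 25.0, 50.8; 4.00: 31.0, 41.8
- violet (time / min: Q / %, D / %): 0.500: 2.1, 88.3; 0.833: 4.7, 80.4; 1.33: 9.8, 70.5; 2.00: 15.1, 60.9; 4.00: 26.4, 41.1; 6.00: 35.2, 29.8
- ochre (time / min: Q / %, D / %): 0.500: 2.3, 86.9; 0.833: 4.5, 79.4; 1.33: 8.6, 70.4; 2.00: 12.8, 59.5; 4.00: 21.4, 42.0; 6.00: 26.2, 31.1

(standard deviation of a reading: 0.5 percentage points)

- the set-up with the highest amount of Q at the outlet or at the end, in percent of the D put in ("none" if the first two lie within 2 percentage points) (south-west / north / east / north-east / none)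
- amount of Q at the outlet or at the end, in percent of the D put in, south-west
- amount of Q at the outlet or at the end, in percent of the D put in, north
- amount of Q at the outlet or at the end, in percent of the D put in, east
- amount of Q at the outlet or at the end, in percent of the D put in, north-east

- the stated concentrations are those of everything mixed, before any reaction; amounts are the same in each set-up
- the feed brings no volume worth counting
- the earlier runs were made in a closed, stirred flask

In east, E comes in evenly over 4.80 min, so the E dosed, summed over the run, equals the full charge standing for 3.60 min, which I called the E-time. What could spoil a count on it I took in turn.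

First, the charge of D. At 4.00 min green, violet and ochre kept 41.8 %, 41.1 % and 42.0 % of their D, a spread of 0.9 percentage points, so I treated D as pseudo-first-order with one half-life.

Second, the reading of that half-life. Green at 3.00 min gave 3.07 min and violet at 6.00 min gave 3.44 min, which moved the D left in east by 4 points.

Last, the order in E, since each earlier run had E at 0.10 M. If E counted for nothing, my estimate for east was the violet reading at 6.00 min, 29.8 % of D, which is 19 points less, a wider gap than the other two. I took first order in E and the violet half-life.

count = E-time / half-life = 3.60 min / 3.44 min = 1.05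

D left = 0.5^count = 48.4 %

Q, read on green at that D left = 26.6 %

This count of half-lives of D on the E-time was my rule.

The forecast named north-east best, with 30 % south-west, 28 % north, 35 % east and 39.5 % north-east, and held east least certain, “as E order is untested”. Its east stood higher than my 26.6 %.

The flask gave north-east as best, with 29.4 % south-west, 30.6 % north, 27.6 % east and 40.0 % north-east.

    D + E ⇌ Z (K = 6.30 M⁻¹, k = 2.66 M⁻¹ min⁻¹)
    Z ⇌ Q (K = 39.1, k = 1.09 min⁻¹)
    D + Z → X (k = 11.0 M⁻¹ min⁻¹)

At 3.00 min east held less E, 54.1 % of its charge, than north-east with 79.7 %. The D left in east, 45.7 %, stands for 1.13 half-lives against my count of 1.05.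

The neighbour of north-east with 0.25 M of E was charged with 2.50 times the E and ran for 6.0 min, so my count gave 4.37 and an estimate of 4.84 % of D left. That neighbour ended with 6.83 % of D and 63.3 % of Q.

All runs were computed from invented constants, noise included.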